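## Retrosynthetic overview

- **Feature:** The chain is numbered C1' (OCH2) to C7' (CMe2). C2'=C3' is an E-trisubstituted alkene with its methyl group and C1' on the same side, which is the pattern left by syn addition of CH3 and a one-carbon electrophile across a terminal C2'≡C3' alkyne.
- **Oxirane C6'–O–C7'** (the only ring made, and made last): C5'-OH-directed Ti/L-(+)-tartrate epoxidation of C6'=C7'. The benzene and α-pyrone rings of the coumarin are bought intact.
- **C1'–O(aryl):** Mitsunobu coupling of the primary allylic alcohol with 7-hydroxy-8-methoxycoumarin.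
- **C3'–CH3 and C1'–C2':** Zr-catalysed methylalumination of the O-silylated (S)-homopropargylic alcohol, then alanate formation and capture of formaldehyde.
- **C4'–C5' and the C5' stereocentre:** catalytic asymmetric propargylboration of 3-methylbut-2-enal with allenylboronic acid pinacol ester.

Key step: step 3

Assumption: the (S)-antipode of TRIP (3,3'-bis(2,4,6-triisopropylphenyl)-BINOL hydrogen phosphate) is taken to give the S carbinol, with the alkenyl group in the place an aryl group holds in the accepted transition-state model; the configuration of 4 is to be checked by Mosher ester analysis, and the antipodal acid is used if the sense is opposite.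

## Route

Step 1
Reactants: 1 3-methylbut-2-enal; 2 allenylboronic acid pinacol ester
Product: 4 (S)-6-methylhept-5-en-1-yn-4-ol, via homopropargyl pinacol borate 3 (not isolated)
Conditions: (S)-TRIP (10 mol %), 4 Å MS, toluene, −20 °C; aq. NaHCO3 work-up
Reagents that add atoms: none
Why: Chiral phosphoric acid-catalysed propargylboration: the allenylboronate adds 1,2 to the enal through a closed six-membered SE2' transition state, which gives only the homopropargylic (not the allenic) carbinol, and the acid bound to a boronate oxygen and to the formyl hydrogen blocks one aldehyde face and so sets C5' (C4 of 4) as S; hydrolysis of borate 3 on work-up frees the alcohol.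

Step 2
Reactants: 4 (S)-6-methylhept-5-en-1-yn-4-ol
Product: 5 tert-butyldimethyl{[(4S)-6-methylhept-5-en-1-yn-4-yl]oxy}silane
Conditions: TBSCl, imidazole, DMF, 0 °C → rt
Reagents that add atoms: tert-butyldimethylsilyl chloride, CC(C)(C)[Si](C)(C)Cl
Why: Imidazole-promoted silylation of a secondary alcohol touches no stereocentre; the ether keeps C5'–O from becoming an aluminium alkoxide that could chelate and isomerise the alkenylmetal of step 3, and it leaves C1'–OH as the only free hydroxyl in step 4.

Step 3
Reactants: 5 tert-butyldimethyl{[(4S)-6-methylhept-5-en-1-yn-4-yl]oxy}silane; 6 trimethylaluminium; 7 paraformaldehyde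
Product: 11 (2E,5S)-5-[(tert-butyldimethylsilyl)oxy]-3,7-dimethylocta-2,6-dien-1-ol, via (E)-alkenyldimethylalane 8 (not isolated), via lithium alkenylalanate 9 (not isolated), via lithium alkoxyalanate 10 (not isolated)
Conditions: Me3Al (2.5 equiv), Cp2ZrCl2 (25 mol %), CH2Cl2, 0 °C → rt; volatiles off in vacuo; n-BuLi (1.1 equiv), hexane–THF, −78 → 0 °C; dried (CH2O)n (excess), 0 °C → rt; aq. Rochelle salt
Reagents that add atoms: trimethylaluminium 6, C[Al](C)C; formaldehyde from paraformaldehyde 7, C=O
Why: Cp2ZrCl2 and Me3Al exchange ligands to give an aluminium-polarised Me–Zr species that adds across C2'≡C3' of 5 in a concerted four-centre syn fashion, metal on the unhindered terminal carbon and methyl on the internal one, after which Zr→Al transmetalation releases (E)-alkenylalane 8 and returns the catalyst. n-BuLi turns the weakly nucleophilic alane into alanate 9, whose alkenyl ligand is transferred to formaldehyde with retention of geometry to give alkoxyalanate 10, which is hydrolysed to 11 on work-up. This is the Negishi zirconium-catalysed carboalumination with ate-complex/paraformaldehyde trapping, the standard entry to (E)-3-methylalk-2-en-1-ols. No ring is closed and no stereocentre is created; C5' is carried through unchanged, insulated from the reacting carbons by C4'H2. The step needs regioselectivity (methyl on C3'), syn stereospecificity and chemoselectivity for the alkyne: the terminal alkyne secures the first, the concerted addition and the non-chelating OTBS group (no alkoxide-assisted E→Z isomerisation of the alkenylmetal) the second, and the inertness of the trisubstituted C6'=C7' alkene to methylzirconation the third.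

Step 4
Reactants: 11 (2E,5S)-5-[(tert-butyldimethylsilyl)oxy]-3,7-dimethylocta-2,6-dien-1-ol; 12 7-hydroxy-8-methoxycoumarin
Product: 13 7-{[(2E,5S)-5-[(tert-butyldimethylsilyl)oxy]-3,7-dimethylocta-2,6-dien-1-yl]oxy}-8-methoxy-2H-chromen-2-one
Conditions: PPh3, DIAD, THF, 0 °C → rt
Reagents that add atoms: none
Why: Mitsunobu etherification: the acidic 7-OH of the coumarin is alkylated by SN2 displacement at the activated primary allylic C1', the only free hydroxyl of 11, so the E geometry and C5' are untouched and no allylic halide has to be handled.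

Step 5
Reactants: 13 7-{[(2E,5S)-5-[(tert-butyldimethylsilyl)oxy]-3,7-dimethylocta-2,6-dien-1-yl]oxy}-8-methoxy-2H-chromen-2-one
Product: 14 7-{[(2E,5S)-5-hydroxy-3,7-dimethylocta-2,6-dien-1-yl]oxy}-8-methoxy-2H-chromen-2-one
Conditions: TBAF, AcOH (1:1), THF, 0 °C → rt
Reagents that add atoms: none
Why: Fluoride-driven desilylation (strong Si–F bond); buffering with acetic acid keeps the medium from opening the pyrone lactone, and the aryl allyl ether, both alkenes and C5' are inert.

Step 6
Reactants: 14 7-{[(2E,5S)-5-hydroxy-3,7-dimethylocta-2,6-dien-1-yl]oxy}-8-methoxy-2H-chromen-2-one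
Product: 15 7-{[(2E,5S)-5-[(2S)-3,3-dimethyloxiran-2-yl]-5-hydroxy-3-methylpent-2-en-1-yl]oxy}-8-methoxy-2H-chromen-2-one (CNP0166233.1)
Conditions: Ti(OiPr)4 (20 mol %), L-(+)-DIPT (26 mol %), TBHP (decane, 1.5 equiv), 4 Å MS, CH2Cl2, −20 °C; sat. aq. Na2SO4 work-up
Reagents that add atoms: tert-butyl hydroperoxide, CC(C)(C)OO
Why: Katsuki–Sharpless epoxidation in its matched kinetic-resolution sense: the C5' alkoxide binds to the Ti–tartrate complex, so only the allylic C6'=C7' bond receives oxygen (not the homoallylic, aryloxy-deactivated C2'=C3' bond or the electron-poor pyrone C3=C4 bond), L-(+)-DIPT delivers it to the face that makes C6' S, and for a (5'S)-carbinol this is the fast-reacting, erythro-forming pairing, which closes the oxirane C6'–O–C7' by concerted syn oxygen transfer.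

## Compound list

1 | 3-methylbut-2-enal | CC(C)=CC=O | starting material
2 | allenylboronic acid pinacol ester | C=C=CB1OC(C)(C)C(C)(C)O1 | starting material
3 | homopropargyl pinacol borate, 2-{[(4S)-6-methylhept-5-en-1-yn-4-yl]oxy}-4,4,5,5-tetramethyl-1,3,2-dioxaborolane (not isolated) | C#CC[C@H](OB1OC(C)(C)C(C)(C)O1)C=C(C)C | intermediate
4 | (S)-6-methylhept-5-en-1-yn-4-ol | C#CC[C@H](O)C=C(C)C | intermediate
5 | tert-butyldimethyl{[(4S)-6-methylhept-5-en-1-yn-4-yl]oxy}silane | C#CC[C@H](O[Si](C)(C)C(C)(C)C)C=C(C)C | intermediate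
6 | trimethylaluminium | C[Al](C)C | starting material
7 | paraformaldehyde (written as formaldehyde) | C=O | starting material
8 | (E)-alkenyldimethylalane, {(1E,4S)-4-[(tert-butyldimethylsilyl)oxy]-2,6-dimethylhepta-1,5-dien-1-yl}dimethylalumane (not isolated) | C[Al](C)/C=C(\C)C[C@H](O[Si](C)(C)C(C)(C)C)C=C(C)C | intermediate
9 | lithium alkenylalanate, lithium butyl(dimethyl)alkenylaluminate from 8 (not isolated) | [Li+].CCCC[Al-](C)(C)/C=C(\C)C[C@H](O[Si](C)(C)C(C)(C)C)C=C(C)C | intermediate
10 | lithium alkoxyalanate, the O-aluminate of 11 (not isolated) | [Li+].CCCC[Al-](C)(C)OC/C=C(\C)C[C@H](O[Si](C)(C)C(C)(C)C)C=C(C)C | intermediate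
11 | (2E,5S)-5-[(tert-butyldimethylsilyl)oxy]-3,7-dimethylocta-2,6-dien-1-ol | OC/C=C(\C)C[C@H](O[Si](C)(C)C(C)(C)C)C=C(C)C | intermediate
12 | 7-hydroxy-8-methoxycoumarin | COc1c(O)ccc2ccc(=O)oc12 | starting material
13 | 7-{[(2E,5S)-5-[(tert-butyldimethylsilyl)oxy]-3,7-dimethylocta-2,6-dien-1-yl]oxy}-8-methoxy-2H-chromen-2-one | COc1c(OC/C=C(\C)C[C@H](O[Si](C)(C)C(C)(C)C)C=C(C)C)ccc2ccc(=O)oc12 | intermediate
14 | 7-{[(2E,5S)-5-hydroxy-3,7-dimethylocta-2,6-dien-1-yl]oxy}-8-methoxy-2H-chromen-2-one | COc1c(OC/C=C(\C)C[C@H](O)C=C(C)C)ccc2ccc(=O)oc12 | intermediate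
15 | 7-{[(2E,5S)-5-[(2S)-3,3-dimethyloxiran-2-yl]-5-hydroxy-3-methylpent-2-en-1-yl]oxy}-8-methoxy-2H-chromen-2-one | COc1c(OC/C=C(\C)C[C@H](O)[C@@H]2OC2(C)C)ccc2ccc(=O)oc12 | target

Total step count: 6. Longest linear sequence: 6 steps (1 → 15).

## Steps most likely to fail

**1. Step 6.** Facial selectivity may erode. The erythro transition state places the C4' chain near the Z-methyl group on C7' (allylic 1,3-strain), so the substrate bias towards threo attack opposes the tartrate control. Slow turnover would also leave time for titanium-promoted opening of the oxirane at its tertiary terminus.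

The fallback applies substrate control first and inverts C5' afterwards. It sets out from 1 and 2 and comes back at 15.
- Steps 1–5 are repeated with the antipodal acid. They lead through (R)-homopropargyl pinacol borate F1 to (R)-6-methylhept-5-en-1-yn-4-ol F2 and its (R)-TBS ether F3.
- The sequence continues via (4R)-alkenyldimethylalane F4, (4R)-lithium alkenylalanate F5 and (5R)-lithium alkoxyalanate F6 to (2E,5R)-5-[(tert-butyldimethylsilyl)oxy]-3,7-dimethylocta-2,6-dien-1-ol F7.
- Coupling and desilylation then give the (5'R)-coumarin silyl ether F8 and the (5'R)-allylic alcohol F9.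
- In F9 the ligand-free hydroxyl-directed epoxidation (Ti(OiPr)4, TBHP, CH2Cl2, −20 °C) should attack the face syn to the hydroxyl in the H-eclipsed conformer. This gives the threo (5'R,6'S)-epoxy alcohol F10, which already has the C6' configuration of the target.
- Mitsunobu inversion with 4-nitrobenzoic acid (PPh3, DIAD, toluene, 0 °C) should give the (5'S,6'S)-4-nitrobenzoate F11. Brief methanolysis (K2CO3, MeOH, 0 °C) then gives 15.

**2. Step 3.** The alanate may be captured incompletely by the sparingly soluble polymeric formaldehyde, so protodemetalation on work-up takes the place of C1'–C2' bond formation. Long exposure to the aluminium Lewis acids may also start ionisation of the allylic C5'–O bond.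

The fallback isolates the alkenyl halide and brings in C1' by palladium catalysis. It sets out from 5 and comes back at 11.
- Alane 8 is generated as before but quenched with iodine (THF, −30 °C) to give tert-butyl{[(1E,4S)-1-iodo-2,6-dimethylhepta-1,5-dien-4-yl]oxy}dimethylsilane F12.
- Methoxycarbonylation with retention of geometry (PdCl2(PPh3)2, CO 1 atm, Et3N, MeOH–DMF, 50 °C) gives methyl (2E,5S)-5-[(tert-butyldimethylsilyl)oxy]-3,7-dimethylocta-2,6-dienoate F13.
- DIBAL-H (CH2Cl2, −78 °C) reduces F13 to 11.

**3. Step 1.** Enantiofacial discrimination may be insufficient, or addition sluggish, because a β,β-disubstituted enal is less electrophilic and offers a smaller steric handle than the usual aldehydes.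

The fallback uses racemic addition followed by enzymatic resolution. It sets out from 1 and comes back at 4.
- Zinc-mediated Barbier propargylation with propargyl bromide (Zn, THF/sat. aq. NH4Cl, 0 °C) gives racemic 6-methylhept-5-en-1-yn-4-ol F14.
- Lipase acylation (CAL-B, vinyl acetate, MTBE, rt) is stopped just past half conversion. By Kazlauskas' rule (alkenyl large, propargyl medium) it should convert the R enantiomer into (R)-6-methylhept-5-en-1-yn-4-yl acetate F15 and leave 4, which is separated by chromatography.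

## Further compounds

F1 | step 6 | (R)-homopropargyl pinacol borate, 2-{[(4R)-6-methylhept-5-en-1-yn-4-yl]oxy}-4,4,5,5-tetramethyl-1,3,2-dioxaborolane | C#CC[C@@H](OB1OC(C)(C)C(C)(C)O1)C=C(C)C
F2 | step 6 | (R)-6-methylhept-5-en-1-yn-4-ol | C#CC[C@@H](O)C=C(C)C
F3 | step 6 | tert-butyldimethyl{[(4R)-6-methylhept-5-en-1-yn-4-yl]oxy}silane | C#CC[C@@H](O[Si](C)(C)C(C)(C)C)C=C(C)C
F4 | step 6 | {(1E,4R)-4-[(tert-butyldimethylsilyl)oxy]-2,6-dimethylhepta-1,5-dien-1-yl}dimethylalumane | C[Al](C)/C=C(\C)C[C@@H](O[Si](C)(C)C(C)(C)C)C=C(C)C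
F5 | step 6 | lithium butyl(dimethyl)alkenylaluminate from F4 | [Li+].CCCC[Al-](C)(C)/C=C(\C)C[C@@H](O[Si](C)(C)C(C)(C)C)C=C(C)C
F6 | step 6 | lithium alkoxyalanate, the O-aluminate of F7 | [Li+].CCCC[Al-](C)(C)OC/C=C(\C)C[C@@H](O[Si](C)(C)C(C)(C)C)C=C(C)C
F7 | step 6 | (2E,5R)-5-[(tert-butyldimethylsilyl)oxy]-3,7-dimethylocta-2,6-dien-1-ol | OC/C=C(\C)C[C@@H](O[Si](C)(C)C(C)(C)C)C=C(C)C
F8 | step 6 | 7-{[(2E,5R)-5-[(tert-butyldimethylsilyl)oxy]-3,7-dimethylocta-2,6-dien-1-yl]oxy}-8-methoxy-2H-chromen-2-one | COc1c(OC/C=C(\C)C[C@@H](O[Si](C)(C)C(C)(C)C)C=C(C)C)ccc2ccc(=O)oc12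
F9 | step 6 | 7-{[(2E,5R)-5-hydroxy-3,7-dimethylocta-2,6-dien-1-yl]oxy}-8-methoxy-2H-chromen-2-one | COc1c(OC/C=C(\C)C[C@@H](O)C=C(C)C)ccc2ccc(=O)oc12
F10 | step 6 | 7-{[(2E,5R)-5-[(2S)-3,3-dimethyloxiran-2-yl]-5-hydroxy-3-methylpent-2-en-1-yl]oxy}-8-methoxy-2H-chromen-2-one (threo) | COc1c(OC/C=C(\C)C[C@@H](O)[C@@H]2OC2(C)C)ccc2ccc(=O)oc12
F11 | step 6 | (1S,3E)-1-[(2S)-3,3-dimethyloxiran-2-yl]-5-[(8-methoxy-2-oxo-2H-chromen-7-yl)oxy]-3-methylpent-3-en-1-yl 4-nitrobenzoate | COc1c(OC/C=C(\C)C[C@H](OC(=O)c3ccc(cc3)[N+](=O)[O-])[C@@H]2OC2(C)C)ccc2ccc(=O)oc12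
F12 | step 3 | tert-butyl{[(1E,4S)-1-iodo-2,6-dimethylhepta-1,5-dien-4-yl]oxy}dimethylsilane | I/C=C(\C)C[C@H](O[Si](C)(C)C(C)(C)C)C=C(C)C
F13 | step 3 | methyl (2E,5S)-5-[(tert-butyldimethylsilyl)oxy]-3,7-dimethylocta-2,6-dienoate | COC(=O)/C=C(\C)C[C@H](O[Si](C)(C)C(C)(C)C)C=C(C)C
F14 | step 1 | racemic 6-methylhept-5-en-1-yn-4-ol | C#CCC(O)C=C(C)C
F15 | step 1 | (R)-6-methylhept-5-en-1-yn-4-yl acetate | C#CC[C@@H](OC(C)=O)C=C(C)C
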